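**Retrosynthetic overview**

1. The target is reached by global O-debenzylation of its hexa-O-benzyl ether, which is disconnected at the C3–O acyl bond (Steglich esterification) into 5,7,3',4'-tetra-O-benzyl-(−)-epicatechin and 3,5-di-O-benzyl-4-O-methylgallic acid.
2. The 3R carbinol comes from the (2R)-flavan-3-one by hydride delivery anti to the C2 aryl group; the ketone comes from a 2-aryl-2H-chromene-3-carbaldehyde by Baeyer–Villiger excision of the formyl carbon, which stands in for the C3 oxygen.
3. Key disconnection: the C3–C4 bond of ring C (the pyran ring), closed by an intramolecular aldol condensation inside an aminocatalytic oxa-Michael/aldol domino between 2,4-bis(benzyloxy)-6-hydroxybenzaldehyde (ring A, O1, C4) and (E)-3,4-bis(benzyloxy)cinnamaldehyde (ring B, C2, C3, temporary formyl carbon). O1–C2 forms first in the same flask and fixes C2.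
4. Enabling feature: C4 is a benzylic carbon on ring A ortho to the ring oxygen O1 (a masked salicylaldehyde carbonyl carbon), and C3, lying between C4 and the O1- and ring-B-bearing C2, carries an oxygen that can be derived from a formyl group. The array C2–C3(CHO)=C4 is therefore the retron of an enal α-carbon condensing onto an aryl aldehyde.
5. Order of ring formation: rings A and B are bought as arenes; ring C is the only ring formed (step 3).

Key step: step 3

Remark: flavan numbering is used throughout (O1, C2, C3, C4, C4a to C8a; ring A = benzo ring, ring B = C2 aryl ring, ring C = pyran ring); the starting aldehydes, the ylide and methyl 3,5-dihydroxy-4-methoxybenzoate are taken to be commercial.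

**Route**

Step 1
Reactants: 1 2,4,6-trihydroxybenzaldehyde
Product: 2 2,4-bis(benzyloxy)-6-hydroxybenzaldehyde
Conditions: BnBr (2.1 equiv), K2CO3, DMF, 0 °C to rt
Reagents that add atoms: benzyl bromide BrCc1ccccc1
Why: Williamson etherification in which the 4-OH and one ortho OH are alkylated while the remaining ortho OH, held in a hydrogen bond to the formyl group and the least acidic, should stay free.

Step 2
Reactants: 3 3,4-bis(benzyloxy)benzaldehyde
Product: 4 (2E)-3-[3,4-bis(benzyloxy)phenyl]prop-2-enal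
Conditions: Ph3P=CHCHO, toluene, 90 °C
Reagents that add atoms: (triphenylphosphoranylidene)acetaldehyde O=CC=P(c1ccccc1)(c1ccccc1)c1ccccc1
Why: Wittig olefination with the stabilized formylmethylene ylide, which should give the E enal as the thermodynamically controlled product.

Step 3
Reactants: 2 2,4-bis(benzyloxy)-6-hydroxybenzaldehyde; 4 (2E)-3-[3,4-bis(benzyloxy)phenyl]prop-2-enal
Product: 7 (2R)-5,7-bis(benzyloxy)-2-[3,4-bis(benzyloxy)phenyl]-2H-chromene-3-carbaldehyde, via oxa-Michael adduct 5 (not isolated), via aldol adduct 6 (not isolated)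
Conditions: (S)-2-[diphenyl(trimethylsilyloxy)methyl]pyrrolidine (20 mol%), 2-nitrobenzoic acid (20 mol%), 4 Å MS, toluene, 0 °C to rt, dark
Reagents that add atoms: none
Why: Iminium activation of enal 4 by the secondary amine lets the phenolic oxygen of 2 add to the β-carbon (oxa-Michael, O1–C2), and the enamine so formed attacks the neighbouring formyl carbon of ring A through its α-carbon (intramolecular aldol, C3–C4), after which loss of water and hydrolysis of the iminium ion return the catalyst and give the conjugated 2H-chromene-3-carbaldehyde. The closest known reaction type is the aminocatalytic domino oxa-Michael/aldol condensation of salicylaldehydes with cinnamaldehydes to 2-aryl-2H-chromene-3-carbaldehydes. Ring C is closed in a 6-(enolexo)-exo-trig aldol step, the only ring-forming event of the synthesis. The single new stereocenter, C2, is set by the catalyst: the CPh2(OSiMe3) group shields one face of the E-configured iminium ion, so that oxygen should add to the open face, which by the usual shielding model corresponds to R at C2; the C3 and C4 centres of the aldol adduct are erased by dehydration. The step needs 1,4- over 1,2-addition, O- over C-alkylation of the electron-rich ring A, and a ring closure that outruns the retro-oxa-Michael reaction; these are secured by the soft iminium acceptor, by the formyl group that deactivates the ring carbons and sits ortho to the phenol so that the aldol is intramolecular, and by the irreversible dehydration to the push-pull enal.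

Step 4
Reactants: 7 (2R)-5,7-bis(benzyloxy)-2-[3,4-bis(benzyloxy)phenyl]-2H-chromene-3-carbaldehyde
Product: 9 (2R)-5,7-bis(benzyloxy)-2-[3,4-bis(benzyloxy)phenyl]chroman-3-one, via enol formate 8 (not isolated)
Conditions: mCPBA, CH2Cl2, 0 °C; aq. NaHCO3 wash; then MeOH, KHCO3 (cat.), 0 °C
Reagents that add atoms: 3-chloroperoxybenzoic acid (mCPBA) OOC(=O)c1cccc(Cl)c1
Why: Baeyer–Villiger oxidation of an α,β-unsaturated aldehyde (a vinylogous Dakin oxidation), in which the alkenyl group, made electron-rich through C4 by the 5- and 7-benzyloxy groups of ring A, should migrate in preference to hydride to give the enol formate, whose mild methanolysis releases the C3 enol that tautomerizes to the ketone with C4 becoming CH2 and C2 untouched.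

Step 5
Reactants: 9 (2R)-5,7-bis(benzyloxy)-2-[3,4-bis(benzyloxy)phenyl]chroman-3-one
Product: 10 (2R,3R)-5,7-bis(benzyloxy)-2-[3,4-bis(benzyloxy)phenyl]chroman-3-ol
Conditions: LiBH(s-Bu)3 (L-Selectride), LiBr, THF, −78 °C; then H2O
Reagents that add atoms: none
Why: Diastereoselective ketone reduction by a bulky trialkylborohydride, which should deliver hydride to C3 from the face opposite the C2 aryl group and so give the axial 3R alcohol cis to that group, the established course for this class of flavan-3-ones.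

Step 6
Reactants: 11 methyl 3,5-dihydroxy-4-methoxybenzoate
Product: 12 methyl 3,5-bis(benzyloxy)-4-methoxybenzoate
Conditions: BnBr, K2CO3, DMF, 60 °C
Reagents that add atoms: benzyl bromide BrCc1ccccc1
Why: Williamson etherification of both phenols, the only nucleophilic sites of the substrate.

Step 7
Reactants: 12 methyl 3,5-bis(benzyloxy)-4-methoxybenzoate
Product: 13 3,5-bis(benzyloxy)-4-methoxybenzoic acid
Conditions: LiOH, THF/MeOH/H2O, 50 °C; then 1 M HCl
Reagents that add atoms: lithium hydroxide [Li+].[OH-]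
Why: Ester saponification by acyl-oxygen cleavage, which leaves the benzyl and methyl ethers intact.

Step 8
Reactants: 10 (2R,3R)-5,7-bis(benzyloxy)-2-[3,4-bis(benzyloxy)phenyl]chroman-3-ol; 13 3,5-bis(benzyloxy)-4-methoxybenzoic acid
Product: 14 (2R,3R)-5,7-bis(benzyloxy)-2-[3,4-bis(benzyloxy)phenyl]chroman-3-yl 3,5-bis(benzyloxy)-4-methoxybenzoate
Conditions: DCC, DMAP (cat.), CH2Cl2, 0 °C to rt
Reagents that add atoms: none
Why: Steglich esterification through the O-acylisourea and the acylpyridinium ion, which acylates the hindered axial 3-OH without breaking the C3–O bond, so that the 3R configuration is retained.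

Step 9
Reactants: 14 (2R,3R)-5,7-bis(benzyloxy)-2-[3,4-bis(benzyloxy)phenyl]chroman-3-yl 3,5-bis(benzyloxy)-4-methoxybenzoate
Product: 15 epicatechin 3-O-(4-O-methylgallate)
Conditions: H2 (1 atm), Pd(OH)2/C, THF/MeOH, rt
Reagents that add atoms: none
Why: Heterogeneous hydrogenolysis of the six benzyl ethers under neutral conditions, which should leave the benzoate ester, the C2–O1 bond and both stereocenters untouched.

**Compound list**

1 | 2,4,6-trihydroxybenzaldehyde | O=Cc1c(O)cc(O)cc1O | starting material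
2 | 2,4-bis(benzyloxy)-6-hydroxybenzaldehyde | O=Cc1c(O)cc(OCc2ccccc2)cc1OCc1ccccc1 | intermediate
3 | 3,4-bis(benzyloxy)benzaldehyde | O=Cc1ccc(OCc2ccccc2)c(OCc2ccccc2)c1 | starting material
4 | (2E)-3-[3,4-bis(benzyloxy)phenyl]prop-2-enal | O=C/C=C/c1ccc(OCc2ccccc2)c(OCc2ccccc2)c1 | intermediate
5 | (3S)-3-[3,4-bis(benzyloxy)phenyl]-3-[3,5-bis(benzyloxy)-2-formylphenoxy]propanal (oxa-Michael adduct, present as its enamine with the catalyst) | O=CC[C@H](Oc1cc(OCc2ccccc2)cc(OCc2ccccc2)c1C=O)c1ccc(OCc2ccccc2)c(OCc2ccccc2)c1 | intermediate (not isolated)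
6 | (2S)-5,7-bis(benzyloxy)-2-[3,4-bis(benzyloxy)phenyl]-4-hydroxychromane-3-carbaldehyde (aldol adduct; C3 and C4 not defined, both lost on dehydration) | O=CC1C(O)c2c(OCc3ccccc3)cc(OCc3ccccc3)cc2O[C@@H]1c1ccc(OCc2ccccc2)c(OCc2ccccc2)c1 | intermediate (not isolated)
7 | (2R)-5,7-bis(benzyloxy)-2-[3,4-bis(benzyloxy)phenyl]-2H-chromene-3-carbaldehyde | O=CC1=Cc2c(OCc3ccccc3)cc(OCc3ccccc3)cc2O[C@@H]1c1ccc(OCc2ccccc2)c(OCc2ccccc2)c1 | intermediate
8 | (2R)-5,7-bis(benzyloxy)-2-[3,4-bis(benzyloxy)phenyl]-2H-chromen-3-yl formate | O=COC1=Cc2c(OCc3ccccc3)cc(OCc3ccccc3)cc2O[C@@H]1c1ccc(OCc2ccccc2)c(OCc2ccccc2)c1 | intermediate (not isolated)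
9 | (2R)-5,7-bis(benzyloxy)-2-[3,4-bis(benzyloxy)phenyl]chroman-3-one | O=C1Cc2c(OCc3ccccc3)cc(OCc3ccccc3)cc2O[C@@H]1c1ccc(OCc2ccccc2)c(OCc2ccccc2)c1 | intermediate
10 | (2R,3R)-5,7-bis(benzyloxy)-2-[3,4-bis(benzyloxy)phenyl]chroman-3-ol (5,7,3',4'-tetra-O-benzyl-(−)-epicatechin) | O[C@@H]1Cc2c(OCc3ccccc3)cc(OCc3ccccc3)cc2O[C@@H]1c1ccc(OCc2ccccc2)c(OCc2ccccc2)c1 | intermediate
11 | methyl 3,5-dihydroxy-4-methoxybenzoate | COC(=O)c1cc(O)c(OC)c(O)c1 | starting material
12 | methyl 3,5-bis(benzyloxy)-4-methoxybenzoate | COC(=O)c1cc(OCc2ccccc2)c(OC)c(OCc2ccccc2)c1 | intermediate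
13 | 3,5-bis(benzyloxy)-4-methoxybenzoic acid | OC(=O)c1cc(OCc2ccccc2)c(OC)c(OCc2ccccc2)c1 | intermediate
14 | (2R,3R)-5,7-bis(benzyloxy)-2-[3,4-bis(benzyloxy)phenyl]chroman-3-yl 3,5-bis(benzyloxy)-4-methoxybenzoate | COc1c(OCc2ccccc2)cc(cc1OCc1ccccc1)C(=O)O[C@@H]1Cc2c(OCc3ccccc3)cc(OCc3ccccc3)cc2O[C@@H]1c1ccc(OCc2ccccc2)c(OCc2ccccc2)c1 | intermediate
15 | epicatechin 3-O-(4-O-methylgallate), (2R,3R)-2-(3,4-dihydroxyphenyl)-5,7-dihydroxychroman-3-yl 3,5-dihydroxy-4-methoxybenzoate | COc1c(O)cc(C(=O)O[C@@H]2Cc3c(O)cc(O)cc3O[C@@H]2c2ccc(O)c(O)c2)cc1O | target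

**Step count and risks**

Total step count: 9. Longest linear sequence: 6 steps (steps 1, 3, 4, 5, 8, 9).

Steps most likely to fail:

1. Step 3. The aldol closure onto the hindered, doubly donor-substituted formyl group may be slow, so that the oxa-Michael adduct reverts and enantiomeric purity is eroded. Thermal or photochemical electrocyclic ring opening of the push-pull chromene would also scramble C2. Fallback (leaves the route at 2 and 4, returns at 9): the same C3–C4 bond is closed by olefin metathesis after C2 has been set by iridium catalysis. Enal 4 is reduced (NaBH4, CeCl3·7H2O, MeOH, 0 °C) to (2E)-3-[3,4-bis(benzyloxy)phenyl]prop-2-en-1-ol F1 and acylated (ClCO2Me, pyridine, CH2Cl2) to the methyl carbonate F2. Allylic etherification of the lithium phenoxide of 2 with F2 ([Ir(cod)Cl]2, BINOL-derived bis(1-phenylethyl)amine phosphoramidite ligand, THF, rt; ligand enantiomer chosen for the S ether) should give the branched allyl aryl ether F3. Wittig methylenation (Ph3PCH3Br, KOtBu, THF, 0 °C) gives the diene F4, and ring-closing metathesis (second-generation Grubbs catalyst, RuCl2(=CHPh)(PCy3)(H2IMes), CH2Cl2, 40 °C) gives the flav-3-ene F5. Hydroboration–oxidation (BH3·THF, 0 °C; NaOH, H2O2) should place the hydroxyl at C3 anti to the aryl group to give the trans alcohol 5,7,3',4'-tetra-O-benzyl-(+)-catechin F6, and Dess–Martin oxidation (CH2Cl2, rt) returns ketone 9.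

2. Step 4. Hydride may migrate instead of the alkenyl group (giving the carboxylic acid), excess peracid may epoxidize the enol formate, or C2 may epimerize in the ketone during the basic methanolysis. Fallback (leaves the route at 7, returns at 9): the formyl carbon is removed by a Curtius degradation under non-basic conditions. Pinnick oxidation of 7 (NaClO2, NaH2PO4, 2-methyl-2-butene, t-BuOH/H2O) gives the 2H-chromene-3-carboxylic acid F7; (PhO)2P(O)N3, Et3N, toluene, rt gives the acyl azide F8, which on warming to 80 °C rearranges to the vinyl isocyanate F9; 1 M HCl, THF, rt hydrolyses F9 through the carbamic acid and the enamine to ketone 9.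

3. Step 1. Over-alkylation, C-benzylation of the phloroglucinol ring and incomplete discrimination between the hydroxyl groups may give mixtures. Fallback (leaves the route at 1, returns at 2): exhaustive benzylation (BnBr, K2CO3, DMF, 60 °C) to 2,4,6-tris(benzyloxy)benzaldehyde F10, then chelation-directed removal of one benzyl group ortho to the formyl group (MgBr2·OEt2, toluene/Et2O, reflux) to give 2.

**Further compounds**

F1 | step 3 | (2E)-3-[3,4-bis(benzyloxy)phenyl]prop-2-en-1-ol | OC/C=C/c1ccc(OCc2ccccc2)c(OCc2ccccc2)c1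
F2 | step 3 | (2E)-3-[3,4-bis(benzyloxy)phenyl]prop-2-en-1-yl methyl carbonate | COC(=O)OC/C=C/c1ccc(OCc2ccccc2)c(OCc2ccccc2)c1
F3 | step 3 | 2,4-bis(benzyloxy)-6-{[(1S)-1-[3,4-bis(benzyloxy)phenyl]prop-2-en-1-yl]oxy}benzaldehyde | C=C[C@H](Oc1cc(OCc2ccccc2)cc(OCc2ccccc2)c1C=O)c1ccc(OCc2ccccc2)c(OCc2ccccc2)c1
F4 | step 3 | 1,5-bis(benzyloxy)-3-{[(1S)-1-[3,4-bis(benzyloxy)phenyl]prop-2-en-1-yl]oxy}-2-ethenylbenzene | C=C[C@H](Oc1cc(OCc2ccccc2)cc(OCc2ccccc2)c1C=C)c1ccc(OCc2ccccc2)c(OCc2ccccc2)c1
F5 | step 3 | (2S)-5,7-bis(benzyloxy)-2-[3,4-bis(benzyloxy)phenyl]-2H-chromene | C1=Cc2c(OCc3ccccc3)cc(OCc3ccccc3)cc2O[C@@H]1c1ccc(OCc2ccccc2)c(OCc2ccccc2)c1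
F6 | step 3 | (2R,3S)-5,7-bis(benzyloxy)-2-[3,4-bis(benzyloxy)phenyl]chroman-3-ol | O[C@H]1Cc2c(OCc3ccccc3)cc(OCc3ccccc3)cc2O[C@@H]1c1ccc(OCc2ccccc2)c(OCc2ccccc2)c1
F7 | step 4 | (2R)-5,7-bis(benzyloxy)-2-[3,4-bis(benzyloxy)phenyl]-2H-chromene-3-carboxylic acid | OC(=O)C1=Cc2c(OCc3ccccc3)cc(OCc3ccccc3)cc2O[C@@H]1c1ccc(OCc2ccccc2)c(OCc2ccccc2)c1
F8 | step 4 | (2R)-5,7-bis(benzyloxy)-2-[3,4-bis(benzyloxy)phenyl]-2H-chromene-3-carbonyl azide | [N-]=[N+]=NC(=O)C1=Cc2c(OCc3ccccc3)cc(OCc3ccccc3)cc2O[C@@H]1c1ccc(OCc2ccccc2)c(OCc2ccccc2)c1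
F9 | step 4 | (2R)-5,7-bis(benzyloxy)-2-[3,4-bis(benzyloxy)phenyl]-3-isocyanato-2H-chromene | O=C=NC1=Cc2c(OCc3ccccc3)cc(OCc3ccccc3)cc2O[C@@H]1c1ccc(OCc2ccccc2)c(OCc2ccccc2)c1
F10 | step 1 | 2,4,6-tris(benzyloxy)benzaldehyde | O=Cc1c(OCc2ccccc2)cc(OCc2ccccc2)cc1OCc1ccccc1
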